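**Plan**

1. Retrosynthesis: remove the seven silyl ethers and cut the terminal stilbene C=C (olefination of a C6 aldehyde). Then cut together the O1–C2 and C3a–C3 bonds of the dihydrofuran fused to the styryl-bearing resorcinol (unit A). The stilbene so exposed is cut the same way again (its C=C, then O1–C2 and C3a–C3 of the second dihydrofuran), leading to piceatannol, a 4-hydroxybenzylphosphonate and two molecules of methyl 3,5-dioxocyclohexane-1-carboxylate.
2. Enabling feature: in each benzofuran the benzene ring carries the ring oxygen (on C7a) and a hydroxyl (on C4) on the two carbons flanking C3a. It is a resorcinol, so C3a is C2 of a cyclohexane-1,3-dione, and as the diazo derivative that carbon becomes an electrophilic carbenoid. The aryl group on the alkene carbon that becomes C2 is para-oxygenated, so the alkene gives its far carbon to C3a and its benzylic cation to the dione oxygen.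
3. Forward: silylated piceatannol + diazodione → dihydrofuran of units B/C → dehydrogenation of the cyclohexenone to the phenol → ester turned into a 4-silyloxystyryl group → second annulation on this new alkene (dihydrofuran of units A/B) → dehydrogenation → ester to 4-silyloxystyryl → global desilylation.
4. Stereochemistry: both rings arise trans from E-alkenes by stepwise closure. Absolute configuration comes from a chiral dirhodium tetracarboxylate, one antipode for the (2S,3S) ring and the other for the (2R,3R) ring. Both stilbene double bonds are set E by Horner–Wadsworth–Emmons olefination.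

Key step: step 10

Assumption: the ester-bearing C6 of 7, 9, 18 and 19 forms as an inconsequential epimer mixture and is drawn without configuration; the catalyst antipode for each annulation is to be fixed from the sense of induction found in step 3 (TBS = tert-butyldimethylsilyl, TBSO = tert-butyldimethylsilyloxy).

**Route**

Step 1
Reactants: 1 piceatannol, (E)-4-[2-(3,5-dihydroxyphenyl)ethenyl]benzene-1,2-diol; 2 tert-butyldimethylsilyl chloride
Product: 3 (E)-1-[3,4-bis(TBSO)phenyl]-2-[3,5-bis(TBSO)phenyl]ethene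
Conditions: TBSCl, imidazole, DMF, rt
Reagents that add atoms: tert-butyldimethylsilyl chloride, CC(C)(C)[Si](C)(C)Cl
Why: Standard phenol silylation masks the oxidisable catechol and every O–H that would intercept a carbenoid, while the alkene stays electron-rich.

Step 2
Reactants: 4 methyl 3,5-dioxocyclohexane-1-carboxylate; 5 4-acetamidobenzenesulfonyl azide
Product: 6 methyl 4-diazo-3,5-dioxocyclohexane-1-carboxylate
Conditions: Et3N, MeCN, 0 °C to rt
Reagents that add atoms: 4-acetamidobenzenesulfonyl azide, CC(=O)Nc1ccc(cc1)S(=O)(=O)N=[N+]=[N-]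
Why: Regitz diazo transfer to the doubly activated methylene of a 1,3-dione is routine and places the diazo carbon, by construction, between the two carbonyl oxygens.

Step 3
Reactants: 3 tetrasilylated piceatannol; 6 diazodione
Product: 7 methyl (2S,3S)-2-[3,4-bis(TBSO)phenyl]-3-[3,5-bis(TBSO)phenyl]-4-oxo-2,3,4,5,6,7-hexahydro-1-benzofuran-6-carboxylate (trans; C6 epimers)
Conditions: Rh2(TCPTTL)4 (dirhodium tetrakis[N-tetrachlorophthaloyl-tert-leucinate], 2 mol %, whichever enantiomer gives the (2S,3S) ring), PhCF3, 40 °C, slow addition of 6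
Reagents that add atoms: methyl 4-diazo-3,5-dioxocyclohexane-1-carboxylate (6), COC(=O)C1CC(=O)C(=[N+]=[N-])C(=O)C1
Why: Proposed new method: the same carbenoid formal [3+2] cycloaddition as in step 10 (carbene carbon attacked by the alkene carbon bearing the 3,5-disilyloxyphenyl ring, cation on the carbon bearing the para-silyloxylated catechol ring, 5-exo-trig O-closure to the trans ring), with the (2S,3S) configuration set by facial selection in the chiral carboxylate pocket; the closest known reaction types are the achiral dirhodium tetraacetate-catalysed cycloaddition of 2-diazocyclohexane-1,3-diones with styrenes and the enantioselective cyclopropanation of alkenes by acceptor/acceptor carbenoids under tert-leucinate dirhodium catalysts.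

Step 4
Reactants: 7 keto ester of units B/C; 8 benzeneselenenyl chloride
Product: 10 methyl (2S,3S)-2-[3,4-bis(TBSO)phenyl]-3-[3,5-bis(TBSO)phenyl]-4-hydroxy-2,3-dihydro-1-benzofuran-6-carboxylate, via α-phenylselanyl ketone 9 (not isolated)
Conditions: LiN(SiMe3)2, THF, −78 °C; PhSeCl, −78 °C; then H2O2, pyridine, CH2Cl2, 0 °C to rt
Reagents that add atoms: none
Why: Kinetic enolisation at C5 (α to the vinylogous-ester carbonyl), α-selenenylation and selenoxide syn-elimination towards the C6–H should give a dienone that tautomerises irreversibly to the phenol, while the non-acidic C2 and C3 stereocentres are untouched.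

Step 5
Reactants: 10 phenol ester; 11 tert-butyldimethylsilyl trifluoromethanesulfonate
Product: 12 methyl (2S,3S)-4-(TBSO)-2-[3,4-bis(TBSO)phenyl]-3-[3,5-bis(TBSO)phenyl]-2,3-dihydro-1-benzofuran-6-carboxylate
Conditions: TBSOTf, 2,6-lutidine, CH2Cl2, 0 °C
Reagents that add atoms: tert-butyldimethylsilyl trifluoromethanesulfonate, CC(C)(C)[Si](C)(C)OS(=O)(=O)C(F)(F)F
Why: The silyl triflate with a hindered pyridine base silylates the hindered phenol next to C3a and removes the last O–H before the second carbenoid step.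

Step 6
Reactants: 12 pentasilylated ester
Product: 13 [(2S,3S)-4-(TBSO)-2-[3,4-bis(TBSO)phenyl]-3-[3,5-bis(TBSO)phenyl]-2,3-dihydro-1-benzofuran-6-yl]methanol
Conditions: iBu2AlH, CH2Cl2, −78 to 0 °C; aq. potassium sodium tartrate
Reagents that add atoms: none
Why: Hydride reduction of an aryl methyl ester to the benzylic alcohol is standard and aryl silyl ethers tolerate the reagent at low temperature.

Step 7
Reactants: 13 benzylic alcohol
Product: 14 (2S,3S)-4-(TBSO)-2-[3,4-bis(TBSO)phenyl]-3-[3,5-bis(TBSO)phenyl]-2,3-dihydro-1-benzofuran-6-carbaldehyde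
Conditions: MnO2, CH2Cl2, rt
Reagents that add atoms: none
Why: Activated manganese dioxide oxidises benzylic alcohols selectively to aldehydes without over-oxidation and without touching silyl ethers.

Step 8
Reactants: 15 diethyl (4-hydroxybenzyl)phosphonate; 2 tert-butyldimethylsilyl chloride
Product: 16 diethyl [4-(TBSO)benzyl]phosphonate
Conditions: TBSCl, imidazole, DMF, rt
Reagents that add atoms: tert-butyldimethylsilyl chloride, CC(C)(C)[Si](C)(C)Cl
Why: Silylation of the phenol allows the phosphonate carbanion to be formed without a competing phenoxide.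

Step 9
Reactants: 14 aldehyde; 16 silylated benzylphosphonate
Product: 17 (2S,3S)-4-(TBSO)-2-[3,4-bis(TBSO)phenyl]-3-[3,5-bis(TBSO)phenyl]-6-[(E)-2-[4-(TBSO)phenyl]ethenyl]-2,3-dihydro-1-benzofuran
Conditions: NaN(SiMe3)2, THF, −78 °C to rt
Reagents that add atoms: diethyl [4-(TBSO)benzyl]phosphonate (16), CCOP(=O)(OCC)Cc1ccc(O[Si](C)(C)C(C)(C)C)cc1
Why: Horner–Wadsworth–Emmons olefination of an aryl aldehyde with a benzylphosphonate anion should give the (E)-stilbene, and the non-nucleophilic amide base spares the aryl silyl ethers and the remote stereocentres.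

Step 10
Reactants: 17 stilbene of units B/C; 6 diazodione
Product: 18 methyl (2R,3R)-3-[(2S,3S)-4-(TBSO)-2-[3,4-bis(TBSO)phenyl]-3-[3,5-bis(TBSO)phenyl]-2,3-dihydro-1-benzofuran-6-yl]-2-[4-(TBSO)phenyl]-4-oxo-2,3,4,5,6,7-hexahydro-1-benzofuran-6-carboxylate (trans; C6 epimers)
Conditions: Rh2(TCPTTL)4 (dirhodium tetrakis[N-tetrachlorophthaloyl-tert-leucinate], 2 mol %, whichever enantiomer gives the new (2R,3R) ring), PhCF3, 40 °C, slow addition of 6
Reagents that add atoms: methyl 4-diazo-3,5-dioxocyclohexane-1-carboxylate (6), COC(=O)C1CC(=O)C(=[N+]=[N-])C(=O)C1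
Why: Proposed new method: the electron-poor dirhodium carboxylate converts 6 into a carbenoid whose carbene carbon (C2 of the dione, the future C3a) is attacked by the stilbene carbon remote from the 4-silyloxyphenyl ring, giving a zwitterion (para-quinone-methide-like benzylic cation at the future C2, dione enolate) that collapses by O-attack, so two carbons that are both nucleophilic in their natural polarity (dione C2 and the stilbene β-carbon) are joined through carbene umpolung. The closest known reaction types are the achiral dirhodium tetraacetate-catalysed formal [3+2] cycloaddition of 2-diazocyclohexane-1,3-diones with styrenes and enol ethers and the enantioselective cyclopropanations of acceptor/acceptor carbenoids with this tert-leucinate catalyst family; catalyst-controlled face selection on a 1,2-diarylalkene is the untested part. The one ring closed is the dihydrofuran, by 5-exo-trig attack of the enolate oxygen on the cationic benzylic carbon, whose C=aryl bond lies outside the new ring. C3 is fixed in the C–C bond-forming event by the chiral carboxylate pocket exposing one face of the E-alkene, and C2 is then set trans to the C3 aryl group by the steric preference of the closure, trans being also the thermodynamic arrangement. Regioselectivity is secured twice: the diazo carbon lies between the two carbonyls, so the new C–C bond can only form at the ring-A carbon flanked by both oxygens, and the para-silyloxy group stabilises the cation only on the carbon that must take the oxygen, the benzofuranyl ring being meta-dioxygenated. Chemoselectivity rests on 17 holding a single alkene, no free O–H and only hindered aryl silyl ethers, and on 6 carrying an ester and not an alkene as its handle, so that it cannot react with itself.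

Step 11
Reactants: 18 keto ester of units A/B/C; 8 benzeneselenenyl chloride
Product: 20 methyl (2R,3R)-3-[(2S,3S)-4-(TBSO)-2-[3,4-bis(TBSO)phenyl]-3-[3,5-bis(TBSO)phenyl]-2,3-dihydro-1-benzofuran-6-yl]-4-hydroxy-2-[4-(TBSO)phenyl]-2,3-dihydro-1-benzofuran-6-carboxylate, via α-phenylselanyl ketone 19 (not isolated)
Conditions: LiN(SiMe3)2, THF, −78 °C; PhSeCl, −78 °C; then H2O2, pyridine, CH2Cl2, 0 °C to rt
Reagents that add atoms: none
Why: As in step 4, enolate selenenylation and selenoxide syn-elimination should dehydrogenate the cyclohexenone to the resorcinol-type phenol of ring A, and 18 holds no other alkene or acidic stereocentre.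

Step 12
Reactants: 20 phenol ester
Product: 21 (2R,3R)-3-[(2S,3S)-4-(TBSO)-2-[3,4-bis(TBSO)phenyl]-3-[3,5-bis(TBSO)phenyl]-2,3-dihydro-1-benzofuran-6-yl]-6-(hydroxymethyl)-2-[4-(TBSO)phenyl]-2,3-dihydro-1-benzofuran-4-ol
Conditions: iBu2AlH (excess), CH2Cl2, −78 to 0 °C; aq. potassium sodium tartrate
Reagents that add atoms: none
Why: Ester reduction as in step 6; the free phenol only consumes one hydride equivalent as an aluminium phenoxide and is returned on work-up.

Step 13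
Reactants: 21 phenolic benzylic alcohol
Product: 22 (2R,3R)-3-[(2S,3S)-4-(TBSO)-2-[3,4-bis(TBSO)phenyl]-3-[3,5-bis(TBSO)phenyl]-2,3-dihydro-1-benzofuran-6-yl]-4-hydroxy-2-[4-(TBSO)phenyl]-2,3-dihydro-1-benzofuran-6-carbaldehyde
Conditions: MnO2, CH2Cl2, rt
Reagents that add atoms: none
Why: Manganese dioxide oxidises the benzylic alcohol selectively, and a phenol meta to the carbinol cannot form a quinone methide and should be left alone.

Step 14
Reactants: 22 phenolic aldehyde; 16 silylated benzylphosphonate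
Product: 23 (2R,3R)-3-[(2S,3S)-4-(TBSO)-2-[3,4-bis(TBSO)phenyl]-3-[3,5-bis(TBSO)phenyl]-2,3-dihydro-1-benzofuran-6-yl]-2-[4-(TBSO)phenyl]-6-[(E)-2-[4-(TBSO)phenyl]ethenyl]-2,3-dihydro-1-benzofuran-4-ol
Conditions: 16 (excess), NaN(SiMe3)2, THF, −78 °C to rt
Reagents that add atoms: diethyl [4-(TBSO)benzyl]phosphonate (16), CCOP(=O)(OCC)Cc1ccc(O[Si](C)(C)C(C)(C)C)cc1
Why: Horner–Wadsworth–Emmons olefination as in step 9 with an extra equivalent of anion for the phenol; the phenoxide is meta to the aldehyde and should not deactivate it, and the (E)-alkene is expected.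

Step 15
Reactants: 23 heptasilyl ether
Product: 24 (2R,3R)-3-[(2S,3S)-2-(3,4-dihydroxyphenyl)-3-(3,5-dihydroxyphenyl)-4-hydroxy-2,3-dihydro-1-benzofuran-6-yl]-2-(4-hydroxyphenyl)-6-[(E)-2-(4-hydroxyphenyl)ethenyl]-2,3-dihydro-1-benzofuran-4-ol (CNP0107857.3)
Conditions: Bu4NF, AcOH, THF, 0 °C to rt, argon
Reagents that add atoms: none
Why: Fluoride cleaves aryl silyl ethers through pentacoordinate silicon, and the acetic acid buffer keeps the catechol, the stilbene and the two trans-dihydrobenzofurans (labile at the para-hydroxybenzylic C–O bonds) away from both strong base and acid.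

**Compound list**

1 | piceatannol | Oc1cc(O)cc(/C=C/c2ccc(O)c(O)c2)c1 | starting material
2 | tert-butyldimethylsilyl chloride | CC(C)(C)[Si](C)(C)Cl | starting material
3 | (E)-1-[3,4-bis(TBSO)phenyl]-2-[3,5-bis(TBSO)phenyl]ethene | CC(C)(C)[Si](C)(C)Oc1cc(O[Si](C)(C)C(C)(C)C)cc(/C=C/c2ccc(O[Si](C)(C)C(C)(C)C)c(O[Si](C)(C)C(C)(C)C)c2)c1 | intermediate
4 | methyl 3,5-dioxocyclohexane-1-carboxylate | COC(=O)C1CC(=O)CC(=O)C1 | starting material
5 | 4-acetamidobenzenesulfonyl azide | CC(=O)Nc1ccc(cc1)S(=O)(=O)N=[N+]=[N-] | starting material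
6 | methyl 4-diazo-3,5-dioxocyclohexane-1-carboxylate | COC(=O)C1CC(=O)C(=[N+]=[N-])C(=O)C1 | intermediate
7 | methyl (2S,3S)-2-[3,4-bis(TBSO)phenyl]-3-[3,5-bis(TBSO)phenyl]-4-oxo-2,3,4,5,6,7-hexahydro-1-benzofuran-6-carboxylate (C6 epimers) | COC(=O)C1CC(=O)C2=C(C1)O[C@H](c1ccc(O[Si](C)(C)C(C)(C)C)c(O[Si](C)(C)C(C)(C)C)c1)[C@H]2c1cc(O[Si](C)(C)C(C)(C)C)cc(O[Si](C)(C)C(C)(C)C)c1 | intermediate
8 | benzeneselenenyl chloride | Cl[Se]c1ccccc1 | starting material
9 | methyl (2S,3S)-2-[3,4-bis(TBSO)phenyl]-3-[3,5-bis(TBSO)phenyl]-4-oxo-5-(phenylselanyl)-2,3,4,5,6,7-hexahydro-1-benzofuran-6-carboxylate (not isolated) | COC(=O)C1C([Se]c3ccccc3)C(=O)C2=C(C1)O[C@H](c1ccc(O[Si](C)(C)C(C)(C)C)c(O[Si](C)(C)C(C)(C)C)c1)[C@H]2c1cc(O[Si](C)(C)C(C)(C)C)cc(O[Si](C)(C)C(C)(C)C)c1 | intermediate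
10 | methyl (2S,3S)-2-[3,4-bis(TBSO)phenyl]-3-[3,5-bis(TBSO)phenyl]-4-hydroxy-2,3-dihydro-1-benzofuran-6-carboxylate | COC(=O)c1cc(O)c2c(c1)O[C@H](c1ccc(O[Si](C)(C)C(C)(C)C)c(O[Si](C)(C)C(C)(C)C)c1)[C@H]2c1cc(O[Si](C)(C)C(C)(C)C)cc(O[Si](C)(C)C(C)(C)C)c1 | intermediate
11 | tert-butyldimethylsilyl trifluoromethanesulfonate | CC(C)(C)[Si](C)(C)OS(=O)(=O)C(F)(F)F | starting material
12 | methyl (2S,3S)-4-(TBSO)-2-[3,4-bis(TBSO)phenyl]-3-[3,5-bis(TBSO)phenyl]-2,3-dihydro-1-benzofuran-6-carboxylate | COC(=O)c1cc(O[Si](C)(C)C(C)(C)C)c2c(c1)O[C@H](c1ccc(O[Si](C)(C)C(C)(C)C)c(O[Si](C)(C)C(C)(C)C)c1)[C@H]2c1cc(O[Si](C)(C)C(C)(C)C)cc(O[Si](C)(C)C(C)(C)C)c1 | intermediate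
13 | [(2S,3S)-4-(TBSO)-2-[3,4-bis(TBSO)phenyl]-3-[3,5-bis(TBSO)phenyl]-2,3-dihydro-1-benzofuran-6-yl]methanol | OCc1cc(O[Si](C)(C)C(C)(C)C)c2c(c1)O[C@H](c1ccc(O[Si](C)(C)C(C)(C)C)c(O[Si](C)(C)C(C)(C)C)c1)[C@H]2c1cc(O[Si](C)(C)C(C)(C)C)cc(O[Si](C)(C)C(C)(C)C)c1 | intermediate
14 | (2S,3S)-4-(TBSO)-2-[3,4-bis(TBSO)phenyl]-3-[3,5-bis(TBSO)phenyl]-2,3-dihydro-1-benzofuran-6-carbaldehyde | O=Cc1cc(O[Si](C)(C)C(C)(C)C)c2c(c1)O[C@H](c1ccc(O[Si](C)(C)C(C)(C)C)c(O[Si](C)(C)C(C)(C)C)c1)[C@H]2c1cc(O[Si](C)(C)C(C)(C)C)cc(O[Si](C)(C)C(C)(C)C)c1 | intermediate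
15 | diethyl (4-hydroxybenzyl)phosphonate | CCOP(=O)(OCC)Cc1ccc(O)cc1 | starting material
16 | diethyl [4-(TBSO)benzyl]phosphonate | CCOP(=O)(OCC)Cc1ccc(O[Si](C)(C)C(C)(C)C)cc1 | intermediate
17 | (2S,3S)-4-(TBSO)-2-[3,4-bis(TBSO)phenyl]-3-[3,5-bis(TBSO)phenyl]-6-[(E)-2-[4-(TBSO)phenyl]ethenyl]-2,3-dihydro-1-benzofuran | CC(C)(C)[Si](C)(C)Oc1ccc(/C=C/c2cc(O[Si](C)(C)C(C)(C)C)c3c(c2)O[C@H](c2ccc(O[Si](C)(C)C(C)(C)C)c(O[Si](C)(C)C(C)(C)C)c2)[C@H]3c2cc(O[Si](C)(C)C(C)(C)C)cc(O[Si](C)(C)C(C)(C)C)c2)cc1 | intermediate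
18 | methyl (2R,3R)-3-[(2S,3S)-4-(TBSO)-2-[3,4-bis(TBSO)phenyl]-3-[3,5-bis(TBSO)phenyl]-2,3-dihydro-1-benzofuran-6-yl]-2-[4-(TBSO)phenyl]-4-oxo-2,3,4,5,6,7-hexahydro-1-benzofuran-6-carboxylate (C6 epimers) | COC(=O)C1CC(=O)C2=C(C1)O[C@@H](c1ccc(O[Si](C)(C)C(C)(C)C)cc1)[C@@H]2c1cc(O[Si](C)(C)C(C)(C)C)c2c(c1)O[C@H](c1ccc(O[Si](C)(C)C(C)(C)C)c(O[Si](C)(C)C(C)(C)C)c1)[C@H]2c1cc(O[Si](C)(C)C(C)(C)C)cc(O[Si](C)(C)C(C)(C)C)c1 | intermediate
19 | 5-(phenylselanyl) derivative of 18: methyl (2R,3R)-3-[(2S,3S)-4-(TBSO)-2-[3,4-bis(TBSO)phenyl]-3-[3,5-bis(TBSO)phenyl]-2,3-dihydro-1-benzofuran-6-yl]-2-[4-(TBSO)phenyl]-4-oxo-5-(phenylselanyl)-2,3,4,5,6,7-hexahydro-1-benzofuran-6-carboxylate (not isolated) | COC(=O)C1C([Se]c3ccccc3)C(=O)C2=C(C1)O[C@@H](c1ccc(O[Si](C)(C)C(C)(C)C)cc1)[C@@H]2c1cc(O[Si](C)(C)C(C)(C)C)c2c(c1)O[C@H](c1ccc(O[Si](C)(C)C(C)(C)C)c(O[Si](C)(C)C(C)(C)C)c1)[C@H]2c1cc(O[Si](C)(C)C(C)(C)C)cc(O[Si](C)(C)C(C)(C)C)c1 | intermediate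
20 | methyl (2R,3R)-3-[(2S,3S)-4-(TBSO)-2-[3,4-bis(TBSO)phenyl]-3-[3,5-bis(TBSO)phenyl]-2,3-dihydro-1-benzofuran-6-yl]-4-hydroxy-2-[4-(TBSO)phenyl]-2,3-dihydro-1-benzofuran-6-carboxylate | COC(=O)c1cc(O)c2c(c1)O[C@@H](c1ccc(O[Si](C)(C)C(C)(C)C)cc1)[C@@H]2c1cc(O[Si](C)(C)C(C)(C)C)c2c(c1)O[C@H](c1ccc(O[Si](C)(C)C(C)(C)C)c(O[Si](C)(C)C(C)(C)C)c1)[C@H]2c1cc(O[Si](C)(C)C(C)(C)C)cc(O[Si](C)(C)C(C)(C)C)c1 | intermediate
21 | (2R,3R)-3-[(2S,3S)-4-(TBSO)-2-[3,4-bis(TBSO)phenyl]-3-[3,5-bis(TBSO)phenyl]-2,3-dihydro-1-benzofuran-6-yl]-6-(hydroxymethyl)-2-[4-(TBSO)phenyl]-2,3-dihydro-1-benzofuran-4-ol | OCc1cc(O)c2c(c1)O[C@@H](c1ccc(O[Si](C)(C)C(C)(C)C)cc1)[C@@H]2c1cc(O[Si](C)(C)C(C)(C)C)c2c(c1)O[C@H](c1ccc(O[Si](C)(C)C(C)(C)C)c(O[Si](C)(C)C(C)(C)C)c1)[C@H]2c1cc(O[Si](C)(C)C(C)(C)C)cc(O[Si](C)(C)C(C)(C)C)c1 | intermediate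
22 | (2R,3R)-3-[(2S,3S)-4-(TBSO)-2-[3,4-bis(TBSO)phenyl]-3-[3,5-bis(TBSO)phenyl]-2,3-dihydro-1-benzofuran-6-yl]-4-hydroxy-2-[4-(TBSO)phenyl]-2,3-dihydro-1-benzofuran-6-carbaldehyde | O=Cc1cc(O)c2c(c1)O[C@@H](c1ccc(O[Si](C)(C)C(C)(C)C)cc1)[C@@H]2c1cc(O[Si](C)(C)C(C)(C)C)c2c(c1)O[C@H](c1ccc(O[Si](C)(C)C(C)(C)C)c(O[Si](C)(C)C(C)(C)C)c1)[C@H]2c1cc(O[Si](C)(C)C(C)(C)C)cc(O[Si](C)(C)C(C)(C)C)c1 | intermediate
23 | (2R,3R)-3-[(2S,3S)-4-(TBSO)-2-[3,4-bis(TBSO)phenyl]-3-[3,5-bis(TBSO)phenyl]-2,3-dihydro-1-benzofuran-6-yl]-2-[4-(TBSO)phenyl]-6-[(E)-2-[4-(TBSO)phenyl]ethenyl]-2,3-dihydro-1-benzofuran-4-ol | CC(C)(C)[Si](C)(C)Oc1ccc(/C=C/c2cc(O)c3c(c2)O[C@@H](c2ccc(O[Si](C)(C)C(C)(C)C)cc2)[C@@H]3c2cc(O[Si](C)(C)C(C)(C)C)c3c(c2)O[C@H](c2ccc(O[Si](C)(C)C(C)(C)C)c(O[Si](C)(C)C(C)(C)C)c2)[C@H]3c2cc(O[Si](C)(C)C(C)(C)C)cc(O[Si](C)(C)C(C)(C)C)c2)cc1 | intermediate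
24 | (2R,3R)-3-[(2S,3S)-2-(3,4-dihydroxyphenyl)-3-(3,5-dihydroxyphenyl)-4-hydroxy-2,3-dihydro-1-benzofuran-6-yl]-2-(4-hydroxyphenyl)-6-[(E)-2-(4-hydroxyphenyl)ethenyl]-2,3-dihydro-1-benzofuran-4-ol | Oc1ccc(/C=C/c2cc(O)c3c(c2)O[C@@H](c2ccc(O)cc2)[C@@H]3c2cc(O)c3c(c2)O[C@H](c2ccc(O)c(O)c2)[C@H]3c2cc(O)cc(O)c2)cc1 | target

**Step count and risks**

Total step count: 15. Longest linear sequence: 13 steps (1, 3 to 7, 9 to 15); steps 2 and 8 are side branches.

Steps most likely to fail: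

Step 10 (labelled). The catalyst may fail to discriminate the faces of the hindered E-1,2-diarylalkene, or capture of the carbenoid may be slow, so that carbene dimerisation and aryl C–H functionalisation take over. The fallback uses known chemistry and sets out from 17 together with the non-diazotised dione 4. Manganese triacetate (Mn(OAc)3·2H2O, catalytic Cu(OAc)2, AcOH, 40 °C) mediates the oxidative dihydrofuran annulation of cyclic 1,3-diones with aryl alkenes. The electrophilic dione C2 radical adds to the alkene carbon remote from the 4-silyloxyphenyl ring, the benzylic radical is oxidised to the cation by a second equivalent of trivalent manganese, and the enol oxygen closes the trans ring. Regiochemistry is the same but there is no face control, so 18 should form together with the keto ester having the (2S,3S) configuration in the new dihydrofuran F1. The mixture is taken through the conditions of step 11, the unwanted isomer passing through its 5-phenylselanyl ketone F2, to give 20 and the phenol ester having the (2S,3S) configuration in the ring-A dihydrofuran F3. Because the other dihydrofuran is fixed as (2S,3S), these two are diastereomers and are separated by chromatography on silica or by preparative HPLC. The route is rejoined at 20.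

Step 3 (labelled). The same two processes may fail here: low enantioselection in the C–C bond-forming event and slow carbenoid capture by the bulky tetrasilylated stilbene. The fallback uses known chemistry and sets out from 3 and dione 4. The manganese triacetate annulation (Mn(OAc)3·2H2O, Cu(OAc)2, AcOH, 40 °C) should give the trans adduct as a racemate, that is 7 with its enantiomer, the (2R,3R) keto ester F4. Aromatisation under the conditions of step 4, the enantiomer passing through the (2R,3R) 5-phenylselanyl ketone F5, leads to racemic phenol, that is 10 with the (2R,3R) phenol ester F6. The enantiomers are resolved by preparative HPLC on a polysaccharide carbamate chiral stationary phase. The route is rejoined at 10.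

Step 11. Enolisation and selenenylation may be unselective on the crowded late intermediate, and the electron-rich silyloxyarenes may suffer oxidative damage during the peroxide treatment. The fallback sets out from 18. Kinetic enolisation and O-silylation (LiN(iPr)2, Me3SiCl, THF, −78 °C) gives the cross-conjugated trimethylsilyl dienol ether F7, which undergoes Saegusa–Ito oxidation (Pd(OAc)2, MeCN, rt). The palladium enolate loses the C6 hydrogen by β-hydride elimination and the dienone tautomerises to the phenol without any peroxide. The route is rejoined at 20.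

**Further compounds**

F1 | step 10 | methyl (2S,3S)-3-[(2S,3S)-4-(TBSO)-2-[3,4-bis(TBSO)phenyl]-3-[3,5-bis(TBSO)phenyl]-2,3-dihydro-1-benzofuran-6-yl]-2-[4-(TBSO)phenyl]-4-oxo-2,3,4,5,6,7-hexahydro-1-benzofuran-6-carboxylate (C6 epimers) | COC(=O)C1CC(=O)C2=C(C1)O[C@H](c1ccc(O[Si](C)(C)C(C)(C)C)cc1)[C@H]2c1cc(O[Si](C)(C)C(C)(C)C)c2c(c1)O[C@H](c1ccc(O[Si](C)(C)C(C)(C)C)c(O[Si](C)(C)C(C)(C)C)c1)[C@H]2c1cc(O[Si](C)(C)C(C)(C)C)cc(O[Si](C)(C)C(C)(C)C)c1
F2 | step 10 | 5-(phenylselanyl) derivative of F1 (not isolated) | COC(=O)C1C([Se]c3ccccc3)C(=O)C2=C(C1)O[C@H](c1ccc(O[Si](C)(C)C(C)(C)C)cc1)[C@H]2c1cc(O[Si](C)(C)C(C)(C)C)c2c(c1)O[C@H](c1ccc(O[Si](C)(C)C(C)(C)C)c(O[Si](C)(C)C(C)(C)C)c1)[C@H]2c1cc(O[Si](C)(C)C(C)(C)C)cc(O[Si](C)(C)C(C)(C)C)c1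
F3 | step 10 | methyl (2S,3S)-3-[(2S,3S)-4-(TBSO)-2-[3,4-bis(TBSO)phenyl]-3-[3,5-bis(TBSO)phenyl]-2,3-dihydro-1-benzofuran-6-yl]-4-hydroxy-2-[4-(TBSO)phenyl]-2,3-dihydro-1-benzofuran-6-carboxylate | COC(=O)c1cc(O)c2c(c1)O[C@H](c1ccc(O[Si](C)(C)C(C)(C)C)cc1)[C@H]2c1cc(O[Si](C)(C)C(C)(C)C)c2c(c1)O[C@H](c1ccc(O[Si](C)(C)C(C)(C)C)c(O[Si](C)(C)C(C)(C)C)c1)[C@H]2c1cc(O[Si](C)(C)C(C)(C)C)cc(O[Si](C)(C)C(C)(C)C)c1
F4 | step 3 | methyl (2R,3R)-2-[3,4-bis(TBSO)phenyl]-3-[3,5-bis(TBSO)phenyl]-4-oxo-2,3,4,5,6,7-hexahydro-1-benzofuran-6-carboxylate (C6 epimers) | COC(=O)C1CC(=O)C2=C(C1)O[C@@H](c1ccc(O[Si](C)(C)C(C)(C)C)c(O[Si](C)(C)C(C)(C)C)c1)[C@@H]2c1cc(O[Si](C)(C)C(C)(C)C)cc(O[Si](C)(C)C(C)(C)C)c1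
F5 | step 3 | 5-(phenylselanyl) derivative of F4 (not isolated) | COC(=O)C1C([Se]c3ccccc3)C(=O)C2=C(C1)O[C@@H](c1ccc(O[Si](C)(C)C(C)(C)C)c(O[Si](C)(C)C(C)(C)C)c1)[C@@H]2c1cc(O[Si](C)(C)C(C)(C)C)cc(O[Si](C)(C)C(C)(C)C)c1
F6 | step 3 | methyl (2R,3R)-2-[3,4-bis(TBSO)phenyl]-3-[3,5-bis(TBSO)phenyl]-4-hydroxy-2,3-dihydro-1-benzofuran-6-carboxylate | COC(=O)c1cc(O)c2c(c1)O[C@@H](c1ccc(O[Si](C)(C)C(C)(C)C)c(O[Si](C)(C)C(C)(C)C)c1)[C@@H]2c1cc(O[Si](C)(C)C(C)(C)C)cc(O[Si](C)(C)C(C)(C)C)c1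
F7 | step 11 | methyl (2R,3R)-3-[(2S,3S)-4-(TBSO)-2-[3,4-bis(TBSO)phenyl]-3-[3,5-bis(TBSO)phenyl]-2,3-dihydro-1-benzofuran-6-yl]-2-[4-(TBSO)phenyl]-4-(trimethylsilyloxy)-2,3,6,7-tetrahydro-1-benzofuran-6-carboxylate (C6 epimers) | COC(=O)C1C=C(O[Si](C)(C)C)C2=C(C1)O[C@@H](c1ccc(O[Si](C)(C)C(C)(C)C)cc1)[C@@H]2c1cc(O[Si](C)(C)C(C)(C)C)c2c(c1)O[C@H](c1ccc(O[Si](C)(C)C(C)(C)C)c(O[Si](C)(C)C(C)(C)C)c1)[C@H]2c1cc(O[Si](C)(C)C(C)(C)C)cc(O[Si](C)(C)C(C)(C)C)c1
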